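At late times the delta run has slowed: its last reading is 59.7 % of the substrate charged, while the balance still leaves c_partner at 0.140 M. Substrate is the limiting reagent of that charge, 0.100 M against 0.200 M of partner. The last readings of the other runs stand at 71.3 % of charge in the beta run and 47.3 % in the theta run, so the share at the last reading shifts with the recipe. The alpha run repeats the delta charge, so the open question is what remains to come after the delta run's last reading.

| flask | substrate | partner | time |
|---|---|---|---|
| delta | 0.100 M | 0.200 M |  |
| theta | 0.300 M | 0.200 M |  |
| beta | 0.100 M | 0.300 M |  |
| alpha | 0.100 M | 0.200 M | 140 h |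

| delta run: time / h | delta run: [target] / M | theta run: time / h | theta run: [target] / M | beta run: time / h | beta run: [target] / M |
|---|---|---|---|---|---|
| 0.92 | 0.0018 | 0.92 | 0.0084 | 0.92 | 0.0032 |
| 1.8 | 0.0044 | 1.8 | 0.0211 | 1.8 | 0.0078 |
| 3.3 | 0.0103 | 3.3 | 0.0527 | 3.3 | 0.0193 |
| 6.3 | 0.0232 | 6.3 | 0.1020 | 6.3 | 0.0464 |
| 12 | 0.0465 | 12 | 0.1327 | 12 | 0.0683 |
| 23 | 0.0597 | 23 | 0.1418 | 23 | 0.0713 |

(each reading ± 3 × 10⁻⁴ M)

- apparent order in [substrate] of the starting rate, round the charge of the delta run (the rate where two percent of its substrate have turned into target) (one fixed amount of target, the same in the runs compared)
- apparent order in [partner] of the starting rate, round the charge of the delta run (the rate where two percent of its substrate have turned into target)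
- target in the alpha run at 140 h, as a share of the substrate charged

- Overall: substrate + partner -> target.
- Constant volume, constant temperature.
- "The second partner" is partner.
- An order is taken over about fifteen percent of the charge, up and down.

My own reckoning climbs a ladder of clocks. In the delta run the rate rises from 0.00196 M h⁻¹ over the first interval to 0.00409 M h⁻¹ between the readings at 6.3 h and 12 h, which I read as target speeding its own making. I therefore treat the close as pseudo-first-order, with c_partner and c_target held at their late values. In the beta run, taking the last reading as the end, the gap shrinks with a time of 2.69 h. Dividing the inverse of that time by the late c_partner and c_target gives the closing constant, the rate of closing per unit of c_partner times c_target 22.8 M⁻² h⁻¹. At the delta run's late concentrations it gives a closing time of 5.24 h, slower than the beta run. The gain of that run's last interval then leaves 0.00185 M to come. The 140 h of the alpha run span 26.7 closing times, so I expect 61.5 %.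

The forecast gives 63 %, range 59 % to 72 %, with orders 1.1 in substrate and 1 in partner, and says “alpha should sit near 63%, with perhaps slight creep”.

The flask gives 61.6 %, with orders 1.0 and 1.1, from these steps:

    substrate ⇌ intermediate, settled at all times (0.4190)
    intermediate + partner → target (0.3319 M⁻¹ h⁻¹)
    substrate + partner + target → 2 target (31.75 M⁻² h⁻¹)
    2 substrate → homo dimer (1.040 M⁻¹ h⁻¹)

The delta run reaches half of its charge at 13.4 h, when 0.0116 M separates it from the alpha value at 140 h. With the closing time 5.24 h, that gap is reckoned at 0.00188 M by 23 h, and the alpha value minus the delta reading there is 0.00194 M. In the theta run the closing constant gives 5.32 h, which puts an estimated 0.00132 M beyond its last reading of 0.1418 M.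

The runs come from a simulation on assumed constants, noise included.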